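**Plan**

1. Retrosynthesis: cut the lactone O–C3 bond (back to a 14-membered 3,4:11,12-bis-epoxy C16 acid), take both epoxide oxygens off (two E olefins), cut C7–C8 (alkenyl iodide plus aldehyde), then C9–C10, C11=C12, C5–C6 and C3=C4, which leads to a keto acetal from (R)-limonene.
2. Forward: limonene gives C1–C3, C12–C17 and C20; the chain grows first at the ketone end (C10/C11, then C8/C9/C19), then at the aldehyde end (C4/C5/C18, then C6/C7); the carbocycle closes at C7–C8, the epoxides follow, and the δ-lactone ring closes last.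
3. Enabling feature: on the lactone ring C1–C2–C3–O–C16–C15 the acyloxy oxygen at C3 is anti to the tertiary hydroxyl at C4. This is what rear-side attack of the C16 carboxylate on C3 of the E-derived (3S,4S)-epoxide leaves behind, and C16 is placed for a 6-exo closure on C3.
4. Stereochemistry: C1 from (R)-limonene; C15 by catalyst-controlled hydrogenation; C7 by Corey–Bakshi–Shibata reduction; C4, C11 and C12 by Shi epoxidation; C3 by inversion of the Shi epoxide in the lactonisation.

Key step: step 22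

Numbering and abbreviations: cembrane numbering is used from compound 7 on (ring carbons C1–C14; C15 on C1 carries C16 and C17; C18, C19 and C20 sit on C4, C8 and C12). TBDPS = tert-butyldiphenylsilyl, PMB = 4-methoxybenzyl.

Assumption: in step 2 the (S)-BINAP complex is taken to give the 15S centre, by analogy with catalyst-controlled hydrogenation of other 2-substituted allylic alcohols; if the sense proved opposite, the (R)-BINAP complex would be used in the same step.

**Route**

Step 1
Reactants: 1 (R)-(+)-limonene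
Product: 4 2-[(1R)-4-methylcyclohex-3-en-1-yl]prop-2-en-1-ol, via 10-lithiolimonene 2 (not isolated), via dimethyl allylboronate 3 (not isolated)
Conditions: n-BuLi, TMEDA, hexane, 25 °C; B(OMe)3, THF, −78 to 25 °C; H2O2, aq NaOH, 0 °C
Reagents that add atoms: hydrogen peroxide, SMILES OO
Why: Allylic lithiation with n-BuLi·TMEDA takes place at the isopropenyl methyl group, the symmetrical 2-substituted allyl anion is trapped on boron and the allylboronate is oxidised to the primary allylic alcohol (lithiation–borylation–oxidation), which leaves the ring stereocentre untouched.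

Step 2
Reactants: 4 2-[(1R)-4-methylcyclohex-3-en-1-yl]prop-2-en-1-ol
Product: 5 (2S)-2-[(1R)-4-methylcyclohex-3-en-1-yl]propan-1-ol
Conditions: H2 (50 atm), Ru(OAc)2[(S)-BINAP] (1 mol %), MeOH, 25 °C
Reagents that add atoms: none
Why: Hydroxyl-directed asymmetric hydrogenation with the BINAP–ruthenium diacetate catalyst reduces only the 2-substituted allylic alcohol (the remote ring olefin cannot chelate), and the (S)-ligand is expected to deliver H2 to the face that makes the new methyl-bearing centre, the future C15, S.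

Step 3
Reactants: 5 (2S)-2-[(1R)-4-methylcyclohex-3-en-1-yl]propan-1-ol
Product: 6 TBDPS ether of 5
Conditions: TBDPSCl, imidazole, CH2Cl2, 0 to 25 °C
Reagents that add atoms: tert-butyl(chloro)diphenylsilane, SMILES CC(C)(C)[Si](Cl)(c1ccccc1)c1ccccc1
Why: Silyl ether formation at the primary alcohol gives a group that should survive the acid, hydride, organolithium and boron halide reagents of steps 4 to 18.

Step 4
Reactants: 6 TBDPS ether of 5
Product: 9 (5R)-7,7-dimethoxy-5-[(2S)-1-(TBDPS-oxy)propan-2-yl]heptan-2-one, via methoxy hydroperoxide aldehyde 7 (not isolated), via methoxy hydroperoxide acetal 8 (not isolated)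
Conditions: O3, CH2Cl2/MeOH, −78 °C; TsOH·H2O (cat.), 25 °C; NaHCO3, Me2S, 25 °C
Reagents that add atoms: ozone, SMILES [O-][O+]=O; methanol, SMILES CO
Why: Ozonolysis of the only olefin in methanol traps the carbonyl oxide at the more substituted carbon as a methoxy hydroperoxide while the aldehyde end is acetalised by acid before reductive work-up, so that the two termini emerge as a free methyl ketone (C12) and a protected aldehyde (C3) (terminus-differentiating ozonolysis).

Step 5
Reactants: 9 keto acetal; 10 triethyl phosphonoacetate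
Product: 11 ethyl (2E,6R)-8,8-dimethoxy-3-methyl-6-[(2S)-1-(TBDPS-oxy)propan-2-yl]oct-2-enoate
Conditions: NaH, THF, 0 °C to reflux; minor Z isomer removed by chromatography
Reagents that add atoms: none
Why: Horner–Wadsworth–Emmons olefination of the methyl ketone should place the ester trans to the larger C13 chain and so give mainly the E trisubstituted enoate C11=C12, with the Z isomer separable.

Step 6
Reactants: 11 E enoate
Product: 12 (2E,6R)-8,8-dimethoxy-3-methyl-6-[(2S)-1-(TBDPS-oxy)propan-2-yl]oct-2-en-1-ol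
Conditions: i-Bu2AlH (2.2 equiv), CH2Cl2, −78 °C; aq potassium sodium tartrate
Reagents that add atoms: none
Why: 1,2-Reduction of the enoate by the aluminium hydride (ester reduction) gives the allylic alcohol without touching the acetal, the silyl ether or the olefin geometry.

Step 7
Reactants: 12 allylic alcohol
Product: 13 (2E,6R)-1-bromo-8,8-dimethoxy-3-methyl-6-[(2S)-1-(TBDPS-oxy)propan-2-yl]oct-2-ene
Conditions: CBr4, PPh3, 2,6-lutidine, CH2Cl2, 0 °C
Reagents that add atoms: carbon tetrabromide, SMILES BrC(Br)(Br)Br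
Why: Appel bromination converts the primary allylic alcohol into the bromide by SN2 displacement of the oxyphosphonium group, and the buffered low temperature keeps the acetal and the olefin position intact.

Step 8
Reactants: 13 allylic bromide; 14 1-(trimethylsilyl)propyne
Product: 15 (3R,6E)-1,1-dimethoxy-6-methyl-3-[(2S)-1-(TBDPS-oxy)propan-2-yl]-11-(trimethylsilyl)undec-6-en-10-yne
Conditions: 14, n-BuLi, THF, −78 to −20 °C; then 13, −78 to 0 °C
Reagents that add atoms: none
Why: The propargylic lithium reagent made from the silylpropyne alkylates the primary allylic bromide at its α-carbon (SN2 alkylation), the silyl group suppressing allenyl coupling, which forms C9–C10 and brings in C8 and C19.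

Step 9
Reactants: 15 enyne acetal
Product: 16 (3R,6E)-6-methyl-3-[(2S)-1-(TBDPS-oxy)propan-2-yl]-11-(trimethylsilyl)undec-6-en-10-ynal
Conditions: PPTS (cat.), acetone/H2O, 50 °C
Reagents that add atoms: water, SMILES O
Why: Acid-catalysed acetal hydrolysis through the oxocarbenium ion frees the C3 aldehyde under conditions mild enough for the silyl ether, the alkynylsilane and the trisubstituted olefin.

Step 10
Reactants: 16 aldehyde; 17 isopropenylmagnesium bromide
Product: 18 (5R,8E)-2,8-dimethyl-5-[(2S)-1-(TBDPS-oxy)propan-2-yl]-13-(trimethylsilyl)trideca-1,8-dien-12-yn-3-ol (C3 epimers)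
Conditions: THF, −78 °C; aq NH4Cl
Reagents that add atoms: none
Why: Grignard 1,2-addition of the isopropenyl group to the aldehyde installs C4, C5 and C18, and the carbinol configuration is immaterial because both epimers converge in step 11.

Step 11
Reactants: 18 allylic alcohol; 19 trimethyl orthoacetate
Product: 21 methyl (4E,7R,10E)-4,10-dimethyl-7-[(2S)-1-(TBDPS-oxy)propan-2-yl]-15-(trimethylsilyl)pentadeca-4,10-dien-14-ynoate, via allyl ketene acetal 20 (not isolated)
Conditions: 19 (excess), EtCO2H (cat.), xylene, 110 to 140 °C, MeOH distilled off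
Reagents that add atoms: none
Why: Johnson–Claisen rearrangement of the mixed ketene acetal through a chair transition state with the C2 chain equatorial should give the E trisubstituted olefin C3=C4 and adds C6 and C7 as the ester.

Step 12
Reactants: 21 silylalkyne ester
Product: 22 methyl (4E,7R,10E)-4,10-dimethyl-7-[(2S)-1-(TBDPS-oxy)propan-2-yl]pentadeca-4,10-dien-14-ynoate
Conditions: K2CO3 (0.2 equiv), MeOH, 25 °C
Reagents that add atoms: none
Why: Base-mediated methanolysis of the alkynyl C–Si bond (protodesilylation) frees the terminal alkyne, while the methyl ester and the TBDPS ether are stable to K2CO3 in methanol.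

Step 13
Reactants: 22 terminal alkyne ester
Product: 24 methyl (4E,7R,10E)-14-iodo-4,10-dimethyl-7-[(2S)-1-(TBDPS-oxy)propan-2-yl]pentadeca-4,10,14-trienoate, via iodoalkenylborane 23 (not isolated)
Conditions: B-iodo-9-BBN, pentane/CH2Cl2, −20 to 0 °C; AcOH, 0 °C; aq NaHCO3
Reagents that add atoms: B-iodo-9-borabicyclo[3.3.1]nonane, SMILES IB1C2CCCC1CCC2
Why: Syn iodoboration of the terminal alkyne puts iodine on the internal carbon and boron on the terminal one, and protodeboronation with acetic acid gives the 2-iodo-1-alkene (haloboration–protonolysis) without touching the trisubstituted olefins, the ester or the silyl ether.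

Step 14
Reactants: 24 iodo ester
Product: 25 (4E,7R,10E)-14-iodo-4,10-dimethyl-7-[(2S)-1-(TBDPS-oxy)propan-2-yl]pentadeca-4,10,14-trienal
Conditions: i-Bu2AlH (1.1 equiv), CH2Cl2, −78 °C; MeOH, aq potassium sodium tartrate
Reagents that add atoms: none
Why: At −78 °C the ester is reduced only as far as the tetrahedral aluminium hemiacetal, which releases the aldehyde on work-up (partial ester reduction), while the alkenyl iodide is inert.

Step 15
Reactants: 25 iodo aldehyde
Product: 26 (1R,3E,11E,15S)-16-(TBDPS-oxy)cembra-3,8(19),11-trien-7-ol (C7 epimers)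
Conditions: CrCl2 (8 equiv), NiCl2 (2 mol %), DMSO/THF, 25 °C, slow addition of 25 to 2 mM final concentration
Reagents that add atoms: none
Why: In the Nozaki–Hiyama–Kishi reaction zerovalent nickel inserts into the C–I bond, the alkenyl group passes to trivalent chromium and adds to the aldehyde only, which closes the 14-membered ring at C7–C8 under high dilution; the C7 configuration is not controlled here and is set in steps 16 and 17.

Step 16
Reactants: 26 macrocyclic allylic alcohol
Product: 27 (1R,3E,11E,15S)-16-(TBDPS-oxy)cembra-3,8(19),11-trien-7-one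
Conditions: Dess–Martin periodinane, NaHCO3, CH2Cl2, 0 to 25 °C
Reagents that add atoms: none
Why: Dess–Martin oxidation converts both C7 epimers into one α-methylene ketone under buffered, non-basic conditions that avoid conjugate addition.

Step 17
Reactants: 27 macrocyclic enone
Product: 28 (1R,3E,7S,11E,15S)-16-(TBDPS-oxy)cembra-3,8(19),11-trien-7-ol
Conditions: (R)-2-methyl-CBS-oxazaborolidine (0.2 equiv), catecholborane, toluene, −78 °C; MeOH, then aq NaOH wash
Reagents that add atoms: none
Why: In the Corey–Bakshi–Shibata reduction the ketone binds the oxazaborolidine with the branched alkenyl group as the large substituent, so that hydride should reach the Re face of C7 and give the 7S alcohol with the (R)-catalyst.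

Step 18
Reactants: 28 7S allylic alcohol
Product: 29 (1R,3E,7S,11E,15S)-7-(PMB-oxy)-16-(TBDPS-oxy)cembra-3,8(19),11-triene
Conditions: NaH, PMBCl, Bu4NI (cat.), THF/DMF, 0 to 25 °C
Reagents that add atoms: 4-methoxybenzyl chloride, SMILES COc1ccc(CCl)cc1
Why: Williamson etherification of the sodium alkoxide gives the PMB ether, which keeps O7 from adding to C4 later and tolerates fluoride, oxoammonium, dioxirane and carbonate conditions.

Step 19
Reactants: 29 PMB/TBDPS diether
Product: 30 (1R,3E,7S,11E,15S)-7-(PMB-oxy)cembra-3,8(19),11-trien-16-ol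
Conditions: Bu4NF, THF, 25 °C
Reagents that add atoms: none
Why: Fluoride-mediated desilylation cleaves the Si–O bond of the primary silyl ether and leaves the PMB ether and the olefins untouched.

Step 20
Reactants: 30 primary alcohol
Product: 32 (1R,3E,7S,11E,15S)-7-(PMB-oxy)cembra-3,8(19),11-trien-16-oic acid, via C16 aldehyde 31 (not isolated)
Conditions: TEMPO (0.2 equiv), PhI(OAc)2 (2.5 equiv), MeCN/H2O, 25 °C
Reagents that add atoms: water, SMILES O
Why: Oxoammonium (TEMPO) oxidation with PhI(OAc)2 in aqueous acetonitrile takes the primary alcohol through the aldehyde hydrate to the acid without touching the olefins or the PMB ether, and the near-neutral medium should keep the α-stereocentre C15 from epimerising.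

Step 21
Reactants: 32 triene acid
Product: 33 (1R,3S,4S,7S,11S,12S,15S)-3,4:11,12-diepoxy-7-(PMB-oxy)cembr-8(19)-en-16-oic acid
Conditions: ent-Shi ketone (1,2:4,5-di-O-isopropylidene-β-L-erythro-2,3-hexodiulo-2,6-pyranose, 0.6 equiv), KHSO5 (as Oxone, 2KHSO5·KHSO4·K2SO4), K2CO3, Bu4NHSO4 (cat.), MeCN/dimethoxymethane/aq Na2B4O7–Na2EDTA buffer (pH 10.5), 0 °C; NaH2PO4 to pH 5 at 0 °C, extraction, used crude at once
Reagents that add atoms: potassium peroxymonosulfate, SMILES [K+].[O-]S(=O)(=O)OO
Why: In the Shi epoxidation the chiral dioxirane attacks through a spiro transition state and oxidises the two electron-rich E trisubstituted olefins faster than the 1,1-disubstituted C8 methylene, and the ketone enantiomer that gives S,S epoxides sets C3, C4, C11 and C12 under reagent control while the acid is held as an unreactive carboxylate at pH 10.5 and 0 °C.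

Step 22
Reactants: 33 bis-epoxy acid
Product: 35 (1R,3R,4S,7S,11S,12S,15S)-11,12-epoxy-4-hydroxy-7-(PMB-oxy)cembr-8(19)-en-16,3-olide, via cesium carboxylate 34 (not isolated)
Conditions: Cs2CO3 (1.5 equiv), DMF, 60 °C; aq NH4Cl
Reagents that add atoms: none
Why: Cs2CO3 turns the acid into cesium carboxylate 34, whose oxygen displaces the epoxide oxygen at C3 from the rear in an intramolecular SN2 reaction, so that C3 inverts from S to R while the oxygen stays on C4 as the tertiary alkoxide and becomes the 4S hydroxyl on work-up. The closest known reaction type is epoxy-acid lactonisation, the intramolecular opening of an epoxide by a carboxylate to a hydroxy lactone. The single ring formed, the δ-lactone C16–O–C3–C2–C1–C15, closes in the 6-exo-tet mode. The single new stereocentre, C3, is fixed by the stereospecific inversion of the (3S,4S)-epoxide set by the Shi catalyst, which places the acyloxy group on C3 anti to the hydroxyl on C4; C15 is untouched and its methyl group ends equatorial on the lactone, trans to the C1–C14 bond. The step needs attack at C3 only, and the alternatives are 7-endo at the fully substituted C4, 7-exo at the fully substituted C12 and 8-endo at C11, all slower than 6-exo attack on the secondary C3 when the nucleophile is a carboxylate in a basic, non-ionising medium. The C7 oxygen is carried as a PMB ether, which takes away the hydroxyl that could otherwise close a tetrahydrofuran onto C4, and the absence of acid keeps the tertiary centres C4 and C12 from opening by a cationic path.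

Step 23
Reactants: 35 lactone PMB ether
Product: 36 CNP0262409.2
Conditions: DDQ, CH2Cl2/aq phosphate buffer (pH 7), 0 °C
Reagents that add atoms: none
Why: Oxidative PMB cleavage by DDQ (single-electron oxidation to the benzylic oxocarbenium ion, then hydrolysis) runs under buffered neutral conditions that should leave the epoxide, the lactone, the tertiary alcohol and the exocyclic olefin intact.

**Compound list**

1 | (R)-(+)-limonene, (4R)-1-methyl-4-(prop-1-en-2-yl)cyclohex-1-ene | CC1=CC[C@@H](CC1)C(C)=C | starting material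
2 | 10-lithiolimonene, {2-[(1R)-4-methylcyclohex-3-en-1-yl]prop-2-en-1-yl}lithium (formed in the flask) | CC1=CC[C@@H](CC1)C(=C)C[Li] | intermediate
3 | dimethyl {2-[(1R)-4-methylcyclohex-3-en-1-yl]prop-2-en-1-yl}boronate (formed in the flask) | CC1=CC[C@@H](CC1)C(=C)CB(OC)OC | intermediate
4 | 2-[(1R)-4-methylcyclohex-3-en-1-yl]prop-2-en-1-ol | CC1=CC[C@@H](CC1)C(=C)CO | intermediate
5 | (2S)-2-[(1R)-4-methylcyclohex-3-en-1-yl]propan-1-ol | CC1=CC[C@@H](CC1)[C@H](C)CO | intermediate
6 | tert-butyl{(2S)-2-[(1R)-4-methylcyclohex-3-en-1-yl]propoxy}diphenylsilane | CC1=CC[C@@H](CC1)[C@H](C)CO[Si](c1ccccc1)(c1ccccc1)C(C)(C)C | intermediate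
7 | (3R)-6-hydroperoxy-6-methoxy-3-[(2S)-1-(TBDPS-oxy)propan-2-yl]heptanal, C6 epimers (formed in the flask) | CC(OC)(OO)CC[C@@H]([C@H](C)CO[Si](c1ccccc1)(c1ccccc1)C(C)(C)C)CC=O | intermediate
8 | (5R)-2-hydroperoxy-2,7,7-trimethoxy-5-[(2S)-1-(TBDPS-oxy)propan-2-yl]heptane, C2 epimers (formed in the flask) | CC(OC)(OO)CC[C@@H]([C@H](C)CO[Si](c1ccccc1)(c1ccccc1)C(C)(C)C)CC(OC)OC | intermediate
9 | (5R)-7,7-dimethoxy-5-[(2S)-1-(TBDPS-oxy)propan-2-yl]heptan-2-one | CC(=O)CC[C@@H]([C@H](C)CO[Si](c1ccccc1)(c1ccccc1)C(C)(C)C)CC(OC)OC | intermediate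
10 | triethyl phosphonoacetate | CCOC(=O)CP(=O)(OCC)OCC | starting material
11 | ethyl (2E,6R)-8,8-dimethoxy-3-methyl-6-[(2S)-1-(TBDPS-oxy)propan-2-yl]oct-2-enoate | CCOC(=O)/C=C(\C)CC[C@@H]([C@H](C)CO[Si](c1ccccc1)(c1ccccc1)C(C)(C)C)CC(OC)OC | intermediate
12 | (2E,6R)-8,8-dimethoxy-3-methyl-6-[(2S)-1-(TBDPS-oxy)propan-2-yl]oct-2-en-1-ol | OC/C=C(\C)CC[C@@H]([C@H](C)CO[Si](c1ccccc1)(c1ccccc1)C(C)(C)C)CC(OC)OC | intermediate
13 | (2E,6R)-1-bromo-8,8-dimethoxy-3-methyl-6-[(2S)-1-(TBDPS-oxy)propan-2-yl]oct-2-ene | BrC/C=C(\C)CC[C@@H]([C@H](C)CO[Si](c1ccccc1)(c1ccccc1)C(C)(C)C)CC(OC)OC | intermediate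
14 | 1-(trimethylsilyl)propyne | CC#C[Si](C)(C)C | starting material
15 | (3R,6E)-1,1-dimethoxy-6-methyl-3-[(2S)-1-(TBDPS-oxy)propan-2-yl]-11-(trimethylsilyl)undec-6-en-10-yne | C[Si](C)(C)C#CCC/C=C(\C)CC[C@@H]([C@H](C)CO[Si](c1ccccc1)(c1ccccc1)C(C)(C)C)CC(OC)OC | intermediate
16 | (3R,6E)-6-methyl-3-[(2S)-1-(TBDPS-oxy)propan-2-yl]-11-(trimethylsilyl)undec-6-en-10-ynal | C[Si](C)(C)C#CCC/C=C(\C)CC[C@@H]([C@H](C)CO[Si](c1ccccc1)(c1ccccc1)C(C)(C)C)CC=O | intermediate
17 | isopropenylmagnesium bromide | CC(=C)[Mg]Br | starting material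
18 | (5R,8E)-2,8-dimethyl-5-[(2S)-1-(TBDPS-oxy)propan-2-yl]-13-(trimethylsilyl)trideca-1,8-dien-12-yn-3-ol, C3 epimers | C[Si](C)(C)C#CCC/C=C(\C)CC[C@@H]([C@H](C)CO[Si](c1ccccc1)(c1ccccc1)C(C)(C)C)CC(O)C(C)=C | intermediate
19 | trimethyl orthoacetate | CC(OC)(OC)OC | starting material
20 | 1-methoxyvinyl ether of 18 at O3, the allyl ketene acetal (formed in the flask) | C[Si](C)(C)C#CCC/C=C(\C)CC[C@@H]([C@H](C)CO[Si](c1ccccc1)(c1ccccc1)C(C)(C)C)CC(OC(=C)OC)C(C)=C | intermediate
21 | methyl (4E,7R,10E)-4,10-dimethyl-7-[(2S)-1-(TBDPS-oxy)propan-2-yl]-15-(trimethylsilyl)pentadeca-4,10-dien-14-ynoate | C[Si](C)(C)C#CCC/C=C(\C)CC[C@@H]([C@H](C)CO[Si](c1ccccc1)(c1ccccc1)C(C)(C)C)C/C=C(\C)CCC(=O)OC | intermediate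
22 | methyl (4E,7R,10E)-4,10-dimethyl-7-[(2S)-1-(TBDPS-oxy)propan-2-yl]pentadeca-4,10-dien-14-ynoate | C#CCC/C=C(\C)CC[C@@H]([C@H](C)CO[Si](c1ccccc1)(c1ccccc1)C(C)(C)C)C/C=C(\C)CCC(=O)OC | intermediate
23 | B-[(1Z)-2-iodoalk-1-enyl]-9-BBN adduct of 22, boron on C19 and iodine on C8 (formed in the flask) | I/C(=C\B1C2CCCC1CCC2)CC/C=C(\C)CC[C@@H]([C@H](C)CO[Si](c1ccccc1)(c1ccccc1)C(C)(C)C)C/C=C(\C)CCC(=O)OC | intermediate
24 | methyl (4E,7R,10E)-14-iodo-4,10-dimethyl-7-[(2S)-1-(TBDPS-oxy)propan-2-yl]pentadeca-4,10,14-trienoate | C=C(I)CC/C=C(\C)CC[C@@H]([C@H](C)CO[Si](c1ccccc1)(c1ccccc1)C(C)(C)C)C/C=C(\C)CCC(=O)OC | intermediate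
25 | (4E,7R,10E)-14-iodo-4,10-dimethyl-7-[(2S)-1-(TBDPS-oxy)propan-2-yl]pentadeca-4,10,14-trienal | C=C(I)CC/C=C(\C)CC[C@@H]([C@H](C)CO[Si](c1ccccc1)(c1ccccc1)C(C)(C)C)C/C=C(\C)CCC=O | intermediate
26 | (1R,3E,11E,15S)-16-(TBDPS-oxy)cembra-3,8(19),11-trien-7-ol, C7 epimers | C=C1CC/C=C(\C)CC[C@@H]([C@H](C)CO[Si](c2ccccc2)(c2ccccc2)C(C)(C)C)C/C=C(\C)CCC1O | intermediate
27 | (1R,3E,11E,15S)-16-(TBDPS-oxy)cembra-3,8(19),11-trien-7-one | C=C1CC/C=C(\C)CC[C@@H]([C@H](C)CO[Si](c2ccccc2)(c2ccccc2)C(C)(C)C)C/C=C(\C)CCC1=O | intermediate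
28 | (1R,3E,7S,11E,15S)-16-(TBDPS-oxy)cembra-3,8(19),11-trien-7-ol | C=C1CC/C=C(\C)CC[C@@H]([C@H](C)CO[Si](c2ccccc2)(c2ccccc2)C(C)(C)C)C/C=C(\C)CC[C@@H]1O | intermediate
29 | (1R,3E,7S,11E,15S)-7-(PMB-oxy)-16-(TBDPS-oxy)cembra-3,8(19),11-triene | C=C1CC/C=C(\C)CC[C@@H]([C@H](C)CO[Si](c2ccccc2)(c2ccccc2)C(C)(C)C)C/C=C(\C)CC[C@@H]1OCc1ccc(OC)cc1 | intermediate
30 | (1R,3E,7S,11E,15S)-7-(PMB-oxy)cembra-3,8(19),11-trien-16-ol | C=C1CC/C=C(\C)CC[C@@H]([C@H](C)CO)C/C=C(\C)CC[C@@H]1OCc1ccc(OC)cc1 | intermediate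
31 | (1R,3E,7S,11E,15S)-7-(PMB-oxy)cembra-3,8(19),11-trien-16-al (formed in the flask) | C=C1CC/C=C(\C)CC[C@@H]([C@H](C)C=O)C/C=C(\C)CC[C@@H]1OCc1ccc(OC)cc1 | intermediate
32 | (1R,3E,7S,11E,15S)-7-(PMB-oxy)cembra-3,8(19),11-trien-16-oic acid | C=C1CC/C=C(\C)CC[C@@H]([C@H](C)C(=O)O)C/C=C(\C)CC[C@@H]1OCc1ccc(OC)cc1 | intermediate
33 | (1R,3S,4S,7S,11S,12S,15S)-3,4:11,12-diepoxy-7-(PMB-oxy)cembr-8(19)-en-16-oic acid | C=C1CC[C@@H]2O[C@@]2(C)CC[C@@H]([C@H](C)C(=O)O)C[C@@H]2O[C@@]2(C)CC[C@@H]1OCc1ccc(OC)cc1 | intermediate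
34 | cesium salt of 33 (formed in the flask) | C=C1CC[C@@H]2O[C@@]2(C)CC[C@@H]([C@H](C)C(=O)[O-])C[C@@H]2O[C@@]2(C)CC[C@@H]1OCc1ccc(OC)cc1.[Cs+] | intermediate
35 | (1R,3R,4S,7S,11S,12S,15S)-11,12-epoxy-4-hydroxy-7-(PMB-oxy)cembr-8(19)-en-16,3-olide, the 7-O-PMB ether of the target | C=C1CC[C@@H]2O[C@@]2(C)CC[C@@H]2C[C@@H](OC(=O)[C@H]2C)[C@@](C)(O)CC[C@@H]1OCc1ccc(OC)cc1 | intermediate
36 | CNP0262409.2, (1R,3R,4S,7S,11S,12S,15S)-11,12-epoxy-4,7-dihydroxycembr-8(19)-en-16,3-olide | C=C1CC[C@@H]2O[C@@]2(C)CC[C@@H]2C[C@@H](OC(=O)[C@H]2C)[C@@](C)(O)CC[C@@H]1O | target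

**Step count and risks**

Total step count: 23. Longest linear sequence: 23 steps, from (R)-limonene 1 to 36; compounds 10, 14, 17 and 19 are used as purchased.

The three steps most likely to fail:

Step 21 (bis-epoxidation on the macrocycle). In the 14-membered ring one face of C3=C4 or C11=C12 may be shielded, so that the ring conformation and not the catalyst decides the face. Oxidation of the C8 methylene may also begin before the second trisubstituted olefin is consumed. Fallback: the olefins are epoxidised on the open chain, where each is an unconstrained trisubstituted E olefin. Setting out from iodo ester 24, the same ent-Shi conditions (the alkenyl iodide is too electron-poor to react) would give the bis-epoxy iodo ester F1. i-Bu2AlH at −78 °C would then give the bis-epoxy iodo aldehyde F2, and CrCl2/NiCl2 ring closure the macrocyclic bis-epoxy allylic alcohol F3 (C7 epimers). Buffered Dess–Martin oxidation would give the bis-epoxy enone F4, and reduction with the (R)-oxazaborolidine and catecholborane the 7S bis-epoxy alcohol F5. NaH/PMBCl would give the bis-epoxy PMB ether F6 and Bu4NF the bis-epoxy primary alcohol F7. TEMPO/PhI(OAc)2 oxidation then comes back to the route at bis-epoxy acid 33.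

Step 15 (ring closure). Intermolecular coupling to oligomers and protodeiodination of the alkenylchromium species may outrun closure of the 14-membered ring. Fallback: nickel-catalysed reductive cyclisation of an ynal. Setting out from alkyne ester 22, i-Bu2AlH at −78 °C would give the ynal F8. Ni(cod)2 with the bulky carbene ligand 1,3-bis(2,6-diisopropylphenyl)imidazol-2-ylidene and Et3SiH in THF under high dilution would join aldehyde and alkyne reductively at the internal alkyne carbon. This would give the macrocyclic triethylsilyl ether F9 with the exocyclic methylene already in place. PPTS in MeOH would remove the secondary triethylsilyl group and leave the primary TBDPS ether, which comes back to the route at 26.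

Step 2 (hydrogenation). The face selectivity may be too low or reversed, and the allylic alcohol may isomerise to the saturated aldehyde instead of being reduced. Fallback: the directing group is changed from hydroxyl to carboxylate. Setting out from dienol 4, MnO2 would give the enal F10 and NaClO2 (NaH2PO4, 2-methyl-2-butene) the acrylic acid F11. Hydrogenation with RuCl2[(S)-DTBM-SEGPHOS](dmf)n, Et3N, MeOH, a catalyst type established for α-substituted acrylic acids, would give the (2S)-acid F12. LiAlH4 reduction then comes back to the route at alcohol 5.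

**Further compounds**

F1 | step 21 | methyl (4S,5S,7R,10S,11S)-4,5:10,11-diepoxy-14-iodo-4,10-dimethyl-7-[(2S)-1-(TBDPS-oxy)propan-2-yl]pentadec-14-enoate (cembrane 3S,4S,11S,12S) | C=C(I)CC[C@@H]1O[C@@]1(C)CC[C@@H]([C@H](C)CO[Si](c2ccccc2)(c2ccccc2)C(C)(C)C)C[C@@H]3O[C@@]3(C)CCC(=O)OC
F2 | step 21 | aldehyde corresponding to F1 (C7 aldehyde in place of the methyl ester) | C=C(I)CC[C@@H]1O[C@@]1(C)CC[C@@H]([C@H](C)CO[Si](c2ccccc2)(c2ccccc2)C(C)(C)C)C[C@@H]3O[C@@]3(C)CCC=O
F3 | step 21 | (1R,3S,4S,11S,12S,15S)-3,4:11,12-diepoxy-16-(TBDPS-oxy)cembr-8(19)-en-7-ol, C7 epimers | C=C1CC[C@@H]2O[C@@]2(C)CC[C@@H]([C@H](C)CO[Si](c3ccccc3)(c3ccccc3)C(C)(C)C)C[C@@H]2O[C@@]2(C)CCC1O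
F4 | step 21 | (1R,3S,4S,11S,12S,15S)-3,4:11,12-diepoxy-16-(TBDPS-oxy)cembr-8(19)-en-7-one | C=C1CC[C@@H]2O[C@@]2(C)CC[C@@H]([C@H](C)CO[Si](c3ccccc3)(c3ccccc3)C(C)(C)C)C[C@@H]2O[C@@]2(C)CCC1=O
F5 | step 21 | (1R,3S,4S,7S,11S,12S,15S)-3,4:11,12-diepoxy-16-(TBDPS-oxy)cembr-8(19)-en-7-ol | C=C1CC[C@@H]2O[C@@]2(C)CC[C@@H]([C@H](C)CO[Si](c3ccccc3)(c3ccccc3)C(C)(C)C)C[C@@H]2O[C@@]2(C)CC[C@@H]1O
F6 | step 21 | (1R,3S,4S,7S,11S,12S,15S)-3,4:11,12-diepoxy-7-(PMB-oxy)-16-(TBDPS-oxy)cembr-8(19)-ene | C=C1CC[C@@H]2O[C@@]2(C)CC[C@@H]([C@H](C)CO[Si](c3ccccc3)(c3ccccc3)C(C)(C)C)C[C@@H]2O[C@@]2(C)CC[C@@H]1OCc1ccc(OC)cc1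
F7 | step 21 | (1R,3S,4S,7S,11S,12S,15S)-3,4:11,12-diepoxy-7-(PMB-oxy)cembr-8(19)-en-16-ol | C=C1CC[C@@H]2O[C@@]2(C)CC[C@@H]([C@H](C)CO)C[C@@H]2O[C@@]2(C)CC[C@@H]1OCc1ccc(OC)cc1
F8 | step 15 | (4E,7R,10E)-4,10-dimethyl-7-[(2S)-1-(TBDPS-oxy)propan-2-yl]pentadeca-4,10-dien-14-ynal | C#CCC/C=C(\C)CC[C@@H]([C@H](C)CO[Si](c1ccccc1)(c1ccccc1)C(C)(C)C)C/C=C(\C)CCC=O
F9 | step 15 | (1R,3E,11E,15S)-16-(TBDPS-oxy)-7-(triethylsilyloxy)cembra-3,8(19),11-triene, C7 epimers | C=C1CC/C=C(\C)CC[C@@H]([C@H](C)CO[Si](c2ccccc2)(c2ccccc2)C(C)(C)C)C/C=C(\C)CCC1O[Si](CC)(CC)CC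
F10 | step 2 | 2-[(1R)-4-methylcyclohex-3-en-1-yl]prop-2-enal | CC1=CC[C@@H](CC1)C(=C)C=O
F11 | step 2 | 2-[(1R)-4-methylcyclohex-3-en-1-yl]prop-2-enoic acid | CC1=CC[C@@H](CC1)C(=C)C(=O)O
F12 | step 2 | (2S)-2-[(1R)-4-methylcyclohex-3-en-1-yl]propanoic acid | CC1=CC[C@@H](CC1)[C@H](C)C(=O)O
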